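**Retrosynthetic overview**
- Target ⇒ desilylation, oxidation of the right-half secondary alcohol and equatorial methyl addition ⇒ a right-ring ketone whose left half is already finished (silyl-protected).
- Right oxepane (O–CMe2 bond) and right cyclohexanone ⇒ one reductive epoxide-opening cascade of a diepoxy enone (new step).
- Enone ⇒ cross-metathesis of the left bicycle (allyl handle) with a diepoxy vinyl ketone.
- Left bicycle ⇒ Wittig methylenation ⇐ first cascade (oxepane C–O bond, then cyclohexanone) of a silyl enol ether made from the same vinyl ketone by conjugate vinylation.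
- Vinyl ketone ⇐ geranyl bromide + Weinreb acetamide, double Shi epoxidation, vinyl Grignard. Ring order: left oxepane → left carbocycle → right oxepane → right carbocycle.

Assumption: reagents (Grignard reagents, silyl reagents, the L-fructose-derived Shi ketone made from L-sorbose) are bought or prepared separately and carry no compound number; "left" is the methylidene/secondary-alcohol bicycle, "right" the oxo/tertiary-alcohol bicycle.

**Step 1**
Reactants: 1 geranyl bromide [(2E)-1-bromo-3,7-dimethylocta-2,6-diene]; 2 N-methoxy-N-methylacetamide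
Product: 3 (4E)-N-methoxy-N,5,9-trimethyldeca-4,8-dienamide
Conditions: LiN(iPr)2, THF, −78 °C; then 1, −78 → −30 °C
Reagents that add atoms: none
Why: Enolate alkylation (SN2) of the Weinreb acetamide lithium enolate by the primary allylic bromide; the E-alkene is carried over and no stereocenter is formed.

**Step 2**
Reactants: 3 dienyl Weinreb amide
Product: 4 3-[(2S,3S)-3-{2-[(2S)-3,3-dimethyloxiran-2-yl]ethyl}-3-methyloxiran-2-yl]-N-methoxy-N-methylpropanamide
Conditions: L-fructose-derived Shi ketone (1,2:4,5-di-O-isopropylidene-β-L-erythro-2,3-hexodiulo-2,6-pyranose, 30 mol %), KHSO5 (as 2KHSO5·KHSO4·K2SO4), K2CO3, Bu4NHSO4, MeCN–CH2(OMe)2, aq. Na2B4O7/Na2H2EDTA buffer (pH 10.5), 0 °C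
Reagents that add atoms: potassium peroxymonosulfate, [K+].[O-]S(=O)(=O)OO
Why: Shi asymmetric epoxidation (chiral dioxirane, spiro transition state) oxidises both trisubstituted alkenes under catalyst control; the L-series ketone gives the (S)-terminal and (S,S)-internal epoxides that later become C3, C5a and C9a of both bicycles.

**Step 3**
Reactants: 4 diepoxy Weinreb amide
Product: 5 5-[(2S,3S)-3-{2-[(2S)-3,3-dimethyloxiran-2-yl]ethyl}-3-methyloxiran-2-yl]pent-1-en-3-one
Conditions: CH2=CHMgBr, THF, −78 → 0 °C; inverse quench into cold 1 M HCl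
Reagents that add atoms: vinylmagnesium bromide, C=C[Mg]Br
Why: Weinreb ketone synthesis: the magnesium chelate stops at mono-addition, the trisubstituted epoxides are inert at low temperature, and the acidic inverse quench removes MeONHMe before it can add to the vinyl ketone.

**Step 4**
Reactants: 5 diepoxy vinyl ketone
Product: 6 tert-butyl{[(3Z)-1-[(2S,3S)-3-{2-[(2S)-3,3-dimethyloxiran-2-yl]ethyl}-3-methyloxiran-2-yl]hepta-3,6-dien-3-yl]oxy}dimethylsilane
Conditions: CH2=CHMgBr, CuBr·SMe2 (10 mol %), TBSCl, HMPA, THF, −78 → −40 °C; Et3N, pH 7 buffer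
Reagents that add atoms: vinylmagnesium bromide, C=C[Mg]Br; tert-butyldimethylsilyl chloride, CC(C)(C)[Si](C)(C)Cl
Why: Copper-catalysed conjugate addition with chlorosilane trapping fixes the enol ether on the carbon that must become ring carbon C6 and installs the allyl handle; the Z-isomer arises from the s-cis enone.

**Step 5**
Reactants: 6 diepoxy silyl enol ether
Product: 7 (3S,5aS,6S,9aS)-3-[(tert-butyldimethylsilyl)oxy]-2,2,5a-trimethyl-6-(prop-2-en-1-yl)octahydro-1-benzoxepin-7(2H)-one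
Conditions: TBSOTf (0.3 equiv), 2,6-di-tert-butyl-4-methylpyridine, CH2Cl2, −78 → −40 °C; Et3N quench
Reagents that add atoms: none
Why: Silyl-triflate-initiated epoxide-opening oxa/carbacyclization cascade: the neighbouring epoxide oxygen opens the silylated terminal epoxide at its tertiary carbon (oxepane C–O bond, C3 retained), then the enol ether opens the epoxonium at the methyl-bearing carbon with inversion through a chair, giving the trans fusion and the equatorial (also thermodynamic) allyl group.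

**Step 6**
Reactants: 7 left bicyclic allyl ketone
Product: 8 tert-butyl{[(3S,5aS,6R,9aS)-2,2,5a-trimethyl-7-methylidene-6-(prop-2-en-1-yl)decahydro-1-benzoxepin-3-yl]oxy}dimethylsilane
Conditions: Ph3PCH3Br, KOtBu, toluene–THF, 0 → 60 °C
Reagents that add atoms: methyltriphenylphosphonium bromide, C[P+](c1ccccc1)(c1ccccc1)c1ccccc1.[Br-]
Why: Wittig methylenation of the hindered cyclohexanone; C6 already holds the thermodynamically preferred equatorial group, so the basic ylide cannot erode it.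

**Step 7**
Reactants: 8 left bicycle with allyl handle; 5 diepoxy vinyl ketone
Product: 9 (2E)-1-[(3S,5aS,6R,9aS)-3-[(tert-butyldimethylsilyl)oxy]-2,2,5a-trimethyl-7-methylidenedecahydro-1-benzoxepin-6-yl]-6-[(2S,3S)-3-{2-[(2S)-3,3-dimethyloxiran-2-yl]ethyl}-3-methyloxiran-2-yl]hex-2-en-4-one
Conditions: 5 (3 equiv), second-generation Hoveyda–Grubbs catalyst RuCl2(H2IMes)(=CH-C6H4-2-OiPr) (5 mol %), CH2Cl2, 40 °C
Reagents that add atoms: none
Why: Olefin cross-metathesis between a monosubstituted alkene and an electron-poor vinyl ketone is cross- and E-selective, while the hindered 1,1-disubstituted methylidene group and the epoxides are inert.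

**Step 8**
Reactants: 9 diepoxy enone
Product: 12 (3S,5aS,6S,9aS)-6-{2-[(3S,5aS,6R,9aS)-3-[(tert-butyldimethylsilyl)oxy]-2,2,5a-trimethyl-7-methylidenedecahydro-1-benzoxepin-6-yl]ethyl}-3-hydroxy-2,2,5a-trimethyloctahydro-1-benzoxepin-7(2H)-one, via dimethyl(phenyl)silyl enol ether 10 (not isolated), via trimethylsilyl ether 11 (not isolated)
Conditions: CuCl(IPr) (5 mol %; IPr = 1,3-bis(2,6-diisopropylphenyl)imidazol-2-ylidene), NaOtBu (5 mol %), PhMe2SiH (1.05 equiv), toluene, 0 °C → rt; then CH2Cl2, 2,6-di-tert-butyl-4-methylpyridine, Me3SiOTf (1.2 equiv), −78 °C; then 1 M HCl, THF, 0 °C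
Reagents that add atoms: none
Why: Proposed new method: a reductive epoxide-opening cascade in which the enone is a latent terminator — copper hydride adds hydride to the β-carbon and Cu–O/Si–H metathesis gives the Z silyl enol ether with the nucleophilic carbon fixed next to the linker; once the silane is consumed, Me3SiOTf silylates the terminal epoxide, the neighbouring epoxide oxygen attacks its tertiary carbon (oxepane C–O bond) and the enol ether opens the epoxonium at the methyl-bearing carbon with inversion via a chair (trans fusion, equatorial side chain, also the thermodynamic epimer); the closest known reactions are the silyl-triflate cascade of isolated diepoxy silyl enol ethers (step 5) and copper-hydride 1,4-hydrosilylation of enones, which have not been combined on an epoxy enone.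

**Step 9**
Reactants: 12 right-ring hydroxy ketone
Product: 13 (3S,5aS,6S,7R,9aS)-6-{2-[(3S,5aS,6R,9aS)-3-[(tert-butyldimethylsilyl)oxy]-2,2,5a-trimethyl-7-methylidenedecahydro-1-benzoxepin-6-yl]ethyl}-2,2,5a,7-tetramethyldecahydro-1-benzoxepine-3,7-diol
Conditions: MeMgBr, CeCl3, THF, −78 → 0 °C; aq. NH4Cl
Reagents that add atoms: methylmagnesium bromide, C[Mg]Br
Why: Organocerium 1,2-addition avoids enolisation of the hindered ketone; the axial face is blocked by the 1,3-diaxial 5a-methyl, so methyl enters equatorially and the new tertiary hydroxyl is axial (7R).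

**Step 10**
Reactants: 13 diol
Product: 14 (5aS,6S,7R,9aS)-6-{2-[(3S,5aS,6R,9aS)-3-[(tert-butyldimethylsilyl)oxy]-2,2,5a-trimethyl-7-methylidenedecahydro-1-benzoxepin-6-yl]ethyl}-7-hydroxy-2,2,5a,7-tetramethyloctahydro-1-benzoxepin-3(2H)-one
Conditions: Dess–Martin periodinane, pyridine, CH2Cl2, 0 °C → rt
Reagents that add atoms: none
Why: Dess–Martin oxidation of the only secondary alcohol; the tertiary alcohol, the silyl ether and the alkene are inert.

**Step 11**
Reactants: 14 silyl-protected keto alcohol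
Product: 15 (5aS,6S,7R,9aS)-7-hydroxy-6-{2-[(3S,5aS,6R,9aS)-3-hydroxy-2,2,5a-trimethyl-7-methylidenedecahydro-1-benzoxepin-6-yl]ethyl}-2,2,5a,7-tetramethyloctahydro-1-benzoxepin-3(2H)-one (CNP0160418.1)
Conditions: HF·pyridine, pyridine, THF, 0 °C → rt
Reagents that add atoms: none
Why: Fluoride-mediated silyl ether cleavage under pyridine buffering leaves the tertiary alcohol, the methylidene group and the α-alkoxy ketone untouched.

**Compound list**
1 | geranyl bromide, (2E)-1-bromo-3,7-dimethylocta-2,6-diene | CC(C)=CCC/C(C)=C/CBr | starting material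
2 | N-methoxy-N-methylacetamide | CC(=O)N(C)OC | starting material
3 | (4E)-N-methoxy-N,5,9-trimethyldeca-4,8-dienamide | CC(C)=CCC/C(C)=C/CCC(=O)N(C)OC | intermediate
4 | 3-[(2S,3S)-3-{2-[(2S)-3,3-dimethyloxiran-2-yl]ethyl}-3-methyloxiran-2-yl]-N-methoxy-N-methylpropanamide | CC1(C)O[C@H]1CC[C@]2(C)O[C@H]2CCC(=O)N(C)OC | intermediate
5 | 5-[(2S,3S)-3-{2-[(2S)-3,3-dimethyloxiran-2-yl]ethyl}-3-methyloxiran-2-yl]pent-1-en-3-one | CC1(C)O[C@H]1CC[C@]2(C)O[C@H]2CCC(=O)C=C | intermediate
6 | tert-butyl{[(3Z)-1-[(2S,3S)-3-{2-[(2S)-3,3-dimethyloxiran-2-yl]ethyl}-3-methyloxiran-2-yl]hepta-3,6-dien-3-yl]oxy}dimethylsilane | CC1(C)O[C@H]1CC[C@]2(C)O[C@H]2CC/C(O[Si](C)(C)C(C)(C)C)=C/CC=C | intermediate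
7 | (3S,5aS,6S,9aS)-3-[(tert-butyldimethylsilyl)oxy]-2,2,5a-trimethyl-6-(prop-2-en-1-yl)octahydro-1-benzoxepin-7(2H)-one (trans-fused, allyl equatorial) | O=C1CC[C@@H]2OC(C)(C)[C@@H](O[Si](C)(C)C(C)(C)C)CC[C@@]2(C)[C@@H]1CC=C | intermediate
8 | tert-butyl{[(3S,5aS,6R,9aS)-2,2,5a-trimethyl-7-methylidene-6-(prop-2-en-1-yl)decahydro-1-benzoxepin-3-yl]oxy}dimethylsilane | C=C1CC[C@@H]2OC(C)(C)[C@@H](O[Si](C)(C)C(C)(C)C)CC[C@@]2(C)[C@@H]1CC=C | intermediate
9 | (2E)-1-[(3S,5aS,6R,9aS)-3-[(tert-butyldimethylsilyl)oxy]-2,2,5a-trimethyl-7-methylidenedecahydro-1-benzoxepin-6-yl]-6-[(2S,3S)-3-{2-[(2S)-3,3-dimethyloxiran-2-yl]ethyl}-3-methyloxiran-2-yl]hex-2-en-4-one | C=C1CC[C@@H]2OC(C)(C)[C@@H](O[Si](C)(C)C(C)(C)C)CC[C@@]2(C)[C@@H]1C/C=C/C(=O)CC[C@@H]1O[C@@]1(C)CC[C@@H]1OC1(C)C | intermediate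
10 | {[(3Z)-1-[(3S,5aS,6R,9aS)-3-[(tert-butyldimethylsilyl)oxy]-2,2,5a-trimethyl-7-methylidenedecahydro-1-benzoxepin-6-yl]-6-[(2S,3S)-3-{2-[(2S)-3,3-dimethyloxiran-2-yl]ethyl}-3-methyloxiran-2-yl]hex-3-en-4-yl]oxy}dimethyl(phenyl)silane | C=C1CC[C@@H]2OC(C)(C)[C@@H](O[Si](C)(C)C(C)(C)C)CC[C@@]2(C)[C@@H]1CC/C=C(\O[Si](C)(C)c1ccccc1)CC[C@@H]1O[C@@]1(C)CC[C@@H]1OC1(C)C | intermediate
11 | trimethylsilyl ether of 12 at the right-half C3 hydroxyl | C=C1CC[C@@H]2OC(C)(C)[C@@H](O[Si](C)(C)C(C)(C)C)CC[C@@]2(C)[C@@H]1CC[C@H]1[C@]2(C)CC[C@H](O[Si](C)(C)C)C(C)(C)O[C@H]2CCC1=O | intermediate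
12 | (3S,5aS,6S,9aS)-6-{2-[(3S,5aS,6R,9aS)-3-[(tert-butyldimethylsilyl)oxy]-2,2,5a-trimethyl-7-methylidenedecahydro-1-benzoxepin-6-yl]ethyl}-3-hydroxy-2,2,5a-trimethyloctahydro-1-benzoxepin-7(2H)-one | C=C1CC[C@@H]2OC(C)(C)[C@@H](O[Si](C)(C)C(C)(C)C)CC[C@@]2(C)[C@@H]1CC[C@H]1[C@]2(C)CC[C@H](O)C(C)(C)O[C@H]2CCC1=O | intermediate
13 | (3S,5aS,6S,7R,9aS)-6-{2-[(3S,5aS,6R,9aS)-3-[(tert-butyldimethylsilyl)oxy]-2,2,5a-trimethyl-7-methylidenedecahydro-1-benzoxepin-6-yl]ethyl}-2,2,5a,7-tetramethyldecahydro-1-benzoxepine-3,7-diol | C=C1CC[C@@H]2OC(C)(C)[C@@H](O[Si](C)(C)C(C)(C)C)CC[C@@]2(C)[C@@H]1CC[C@H]1[C@]2(C)CC[C@H](O)C(C)(C)O[C@H]2CC[C@@]1(C)O | intermediate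
14 | (5aS,6S,7R,9aS)-6-{2-[(3S,5aS,6R,9aS)-3-[(tert-butyldimethylsilyl)oxy]-2,2,5a-trimethyl-7-methylidenedecahydro-1-benzoxepin-6-yl]ethyl}-7-hydroxy-2,2,5a,7-tetramethyloctahydro-1-benzoxepin-3(2H)-one | C=C1CC[C@@H]2OC(C)(C)[C@@H](O[Si](C)(C)C(C)(C)C)CC[C@@]2(C)[C@@H]1CC[C@H]1[C@]2(C)CCC(=O)C(C)(C)O[C@H]2CC[C@@]1(C)O | intermediate
15 | (5aS,6S,7R,9aS)-7-hydroxy-6-{2-[(3S,5aS,6R,9aS)-3-hydroxy-2,2,5a-trimethyl-7-methylidenedecahydro-1-benzoxepin-6-yl]ethyl}-2,2,5a,7-tetramethyloctahydro-1-benzoxepin-3(2H)-one | C=C1CC[C@@H]2OC(C)(C)[C@@H](O)CC[C@@]2(C)[C@@H]1CC[C@H]1[C@]2(C)CCC(=O)C(C)(C)O[C@H]2CC[C@@]1(C)O | target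

**Step count and risk**
Total step count: 11. Longest linear sequence: 11 (steps 1–11; compound 5 is used twice, in step 4 and as the metathesis partner in step 7).

The three steps most likely to fail:

Step 8 (the new reductive cascade). Risks are incomplete conjugate reduction, left-over hydride intercepting the cationic intermediates, and copper residues disturbing the silyl triflate stage. The fallback is known chemistry; it sets out from 9 and comes back at 12. Enone 9 is submitted to RhCl(PPh3)3-catalysed 1,4-hydrosilylation with Et3SiH (benzene, 50 °C) to give the isolable silyl enol ether triethyl{[(3Z)-1-[(3S,5aS,6R,9aS)-3-[(tert-butyldimethylsilyl)oxy]-2,2,5a-trimethyl-7-methylidenedecahydro-1-benzoxepin-6-yl]-6-[(2S,3S)-3-{2-[(2S)-3,3-dimethyloxiran-2-yl]ethyl}-3-methyloxiran-2-yl]hex-3-en-4-yl]oxy}silane F1. This is purified on triethylamine-deactivated silica and then put through the established Me3SiOTf/2,6-di-tert-butyl-4-methylpyridine cascade (CH2Cl2, −78 °C) and a dilute HCl work-up, passing through trimethylsilyl ether 11 to hydroxy ketone 12.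

Step 5 (first cascade). Risks are protodesilylation of the enol ether, incomplete turnover of the silyl transfer and interference by the pendant vinyl group.

Step 9 (methyl addition to the hindered ketone). Risks are enolisation and low conversion. The fallback sets out from 12 and comes back at 13. Methylene transfer with dimethylsulfonium methylide (Me3S+ I−, NaH, DMSO–THF, 0 °C) gives the spiro-epoxide (3S,5aS,6S,7R,9aS)-6-{2-[(3S,5aS,6R,9aS)-3-[(tert-butyldimethylsilyl)oxy]-2,2,5a-trimethyl-7-methylidenedecahydro-1-benzoxepin-6-yl]ethyl}-2,2,5a-trimethyloctahydro-2H-spiro[1-benzoxepine-7,2'-oxiran]-3-ol F2; the CH2 enters equatorially for the same steric reason, leaving the oxygen axial. LiBHEt3 (THF, 0 °C) opens the epoxide at the CH2 carbon and gives diol 13.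

**Further compounds**
F1 | step 8 | triethyl{[(3Z)-1-[(3S,5aS,6R,9aS)-3-[(tert-butyldimethylsilyl)oxy]-2,2,5a-trimethyl-7-methylidenedecahydro-1-benzoxepin-6-yl]-6-[(2S,3S)-3-{2-[(2S)-3,3-dimethyloxiran-2-yl]ethyl}-3-methyloxiran-2-yl]hex-3-en-4-yl]oxy}silane | C=C1CC[C@@H]2OC(C)(C)[C@@H](O[Si](C)(C)C(C)(C)C)CC[C@@]2(C)[C@@H]1CC/C=C(\O[Si](CC)(CC)CC)CC[C@@H]1O[C@@]1(C)CC[C@@H]1OC1(C)C
F2 | step 9 | (3S,5aS,6S,7R,9aS)-6-{2-[(3S,5aS,6R,9aS)-3-[(tert-butyldimethylsilyl)oxy]-2,2,5a-trimethyl-7-methylidenedecahydro-1-benzoxepin-6-yl]ethyl}-2,2,5a-trimethyloctahydro-2H-spiro[1-benzoxepine-7,2'-oxiran]-3-ol | C=C1CC[C@@H]2OC(C)(C)[C@@H](O[Si](C)(C)C(C)(C)C)CC[C@@]2(C)[C@@H]1CC[C@H]1[C@]2(C)CC[C@H](O)C(C)(C)O[C@H]2CC[C@@]1(C3)O3
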